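## The problem

Compound 23 is methyl (2S,3S,4S)-4-{2-[2-(3,4-dihydroxyphenyl)ethoxy]-2-oxoethyl}-3-formyl-2-methyl-3,4-dihydro-2H-pyran-5-carboxylate, the hydroxytyrosol ester of elenolic acid. The ring is numbered O1, C2 (methyl), C3 (formyl), C4 (acetate arm), C5 (methyl ester), C6 (enol-ether CH); this numbering is kept for every ring compound below, lactol 18 included.

There is only one ring, so the task is the three contiguous stereocentres on a β-alkoxyacrylate: C2/C3 cis and C3/C4 trans. C2 and C3 are neighbours and can be made together in an aldol-type bond formation. C4 can then be controlled by them, if the ring is closed in a way that makes C4 stereogenic only at that moment.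

Three groups are fragile. The C3 aldehyde has an acidic α-hydrogen and carries O1, a vinylogous carboxylate leaving group, in the β-position, so base epimerises C3 or opens the ring by E1cB. The catechol is easily oxidised, above all as its anion. The two esters differ only in conjugation and must be told apart.

The feature that opens a short route is at C4 and C6. C4 bears three two-carbon arms that each end in a carbonyl carbon (C3–CHO, C5–CO2Me, CH2–CO2R). In an open-chain precursor with two identical CH2CO2Me arms, C4 is therefore not a stereocentre. C6 is a single formyl-level carbon between O1 and C5, so it can be brought in as a formate ester on O1 and handed over to carbon.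

## Retrosynthesis

**23 ⇒ 22 (unmasking of C3).** The aldehyde is the most base-sensitive group, so it is carried as its dimethyl acetal and released last. The forward step must be acidic, free of base, and short enough not to epimerise C3.

**22 ⇒ 20 + 21 (side-chain ester, O–CH2 bond).** The ester is cut at the alkyl C–O bond into acid 20 and hydroxytyrosol 21. A Mitsunobu coupling activates the alcohol and not the acid, and the carboxylic acid is far more acidic than the catechol hydroxyls, so 21 should be usable unprotected. This saves the protection and deprotection of the catechol that an acyl-activation route would need.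

**20 ⇒ 19 (ester differentiation).** Acid 20 comes from diester 19 by hydrolysis of the aliphatic methyl ester only. The C5 ester is a vinylogous carbonate and much less electrophilic. With C3 still an acetal, there is no E1cB pathway under hydroxide.

**19 ⇒ 17 (key cut, C5–C6, ring opening).** Cutting C5–C6 and returning C6 to O1 as a formate gives 17, dimethyl 3-[(2S,3S)-3-(formyloxy)-1,1-dimethoxybutan-2-yl]pentanedioate.
- Compared with the neighbouring cuts: cutting O1–C6 instead would lead to an intermolecular formylation with no control over which arm reacts and a risk of double formylation. Cutting C4–C5 or C3–C4 would require C4 to be set in a separate step.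
- Simplification: 17 has two stereocentres instead of three, no ring, and two identical arms on C4.
- Demand on the forward step: an ester enolate of one arm must attack the tethered formate, and C2/C3 must select between the two diastereotopic arms. In the six-membered chair, an equatorial C2 methyl forces the cis C3 acetal axial. This costs little because its 1,3-partners are O1 and the sp2 carbon C5. The spectator arm then avoids allylic strain with the planar enolate by standing axial, anti to the acetal, which is the 3,4-trans arrangement of the target.

**17 ⇒ 16 ⇒ 14 ⇒ 11 (formate and acetal from a syn-aldol adduct).** The formate is traced to the C2-epimeric alcohol 16 through a Mitsunobu reaction with formic acid, which inverts C2 and installs the formyl group in one operation. Acetal 16 comes from aldehyde 14, which comes from the silylated aldol adduct 12 through thioester 13. The thioester route is chosen because its reduction is neutral and leaves the two methyl esters alone. Hydride cleavage of the auxiliary would not, and would liberate an alkoxide δ to two esters.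

**11 ⇒ 8 + 9 (C2–C3 bond).** The C2–C3 bond is cut by an aldol disconnection into imide 8 and acetaldehyde 9. The target needs the anti relationship, but auxiliary-based anti-aldol methods are weakest with a small enolisable aldehyde, and ester-based ones would not distinguish the auxiliary ester from the two methyl esters. The boron-mediated syn-aldol of an N-acyl oxazolidinone is reliable with acetaldehyde and selective for the imide, and the later inversion costs no extra step. The forward step sets C3 in its final configuration.

**8 ⇒ 5 + 6; 5 ⇒ 3 ⇒ 1 + 2 (the three arms).** Imide 8 is the acylated auxiliary 6. Acid 5 is a methanetriacetic acid with one arm distinguished. It arises by cutting one C4–CH2 bond: Michael addition of di-tert-butyl malonate 2 to dimethyl glutaconate 1 gives 3, and acidolysis and decarboxylation free the single acid. The tert-butyl/methyl pair gives the arm differentiation without any selective step.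

## Roads not taken

**Alternative 1: oxa-Diels–Alder with lactone-to-dihydropyran ring switch.**
- Cut: C2–C3 and a temporary O1–C(acetal) bond.
- Forward key step: acetaldehyde 9 and (1E,3E)-5-(benzyloxy)-1-methoxypenta-1,3-diene A1 combine under a chiral Lewis acid to give the all-cis dihydropyran A2. Oxidation of the acetal to the unsaturated lactone A3, conjugate addition of an acetate equivalent anti to the C5 substituent, α-formylation and acidic methanolysis would then rebuild the ring as the target dihydropyran.
- Merits: catalytic and auxiliary-free; C2 and C3 arise in one step from achiral materials; C4 is set by a well-understood substrate bias; every step has a known counterpart.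
- Weak points: acetaldehyde is a small, volatile, enolisable heterodienophile, so the enantioselectivity is uncertain. The ring is built twice. The C3 carbon travels as a benzyloxymethyl group, so debenzylation beside an enol ether and a late oxidation to the epimerisable aldehyde are needed.
- Comparison: the step count would be similar or higher. This road is better in that nothing in it is unproven. The chosen plan sets against it a C3 carbon at the aldehyde oxidation level throughout, a single ring closure, and C4 set in that same closure.

**Alternative 2: iminium–enamine oxa-Michael/Michael annulation.**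
- Cut: O1–C2 and C3–C4.
- Forward key step: (E)-but-2-enal A4, as the iminium ion of a chiral secondary amine, takes up the enol oxygen of dienol diester A5 at C2. The resulting enamine closes onto the enoate (6-exo-trig) to give A6, the bis-silyl ether of the target.
- Merits: by far the shortest road. Skeleton, all three stereocentres, the correct oxidation level and the side chain arrive in one operation.
- Weak points: A5 is a 2-formylglutaconate, which is prone to cyclise to a 2-pyranone or to polymerise. The enol oxygen is a weak, reversible oxa-Michael donor, so the C2 configuration can erode. The C3 formyl centre stays epimerisable under the amine, so the C2/C3 cis relationship would be under thermodynamic rather than catalyst control. The product is exposed to base-like conditions that can reopen the ring.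
- Comparison: if it worked, this road would beat the chosen plan by many steps. The chosen plan offers stable intermediates, each stereocentre set by a separately defensible element, and no exposure of the free aldehyde to amines.

**Alternative 3: vinyl-radical closure of C4–C5.**
- Cut: C4–C5.
- Forward key step: the C5 vinyl radical from the α-bromo-β-alkoxyacrylate A7 (Bu3SnH, AIBN) adds 6-exo-trig to C4 of the tethered (E)-enoate to give A8.
- Merits: neutral conditions; a well-known mode of closure; the side-chain ester is in place before cyclisation; the ring closure itself is more certain than in the chosen plan.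
- Weak points: C2 and C3 must be made beforehand, and the hindered secondary alcohol must be turned into the bromo-alkoxyacrylate. The cis C2/C3 pair forces one substituent axial in the transition state, so the C4 selectivity is hard to predict. C3 is carried as a silyloxymethyl group, so an alkyl silyl ether must be removed beside two aryl silyl ethers, the alcohol oxidised to the sensitive aldehyde, and the catechol then freed with fluoride in the presence of that aldehyde.
- Comparison: length is comparable. The radical road is safer for ring formation. The chosen plan avoids the late redox and deprotection sequence at the most fragile stage and uses no tin.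

Key step: step 10

Assumption: compounds 1, 2, 6, 9 and 21 are taken as purchased; the two CH2CO2Me arms of 3–17 are identical, so C4 carries no descriptor before step 10.

## Route

Step 1
Reactants: 1 dimethyl (E)-pent-2-enedioate (dimethyl glutaconate); 2 di-tert-butyl propanedioate (di-tert-butyl malonate)
Product: 3 1,1-di-tert-butyl 3-methyl 2-(2-methoxy-2-oxoethyl)propane-1,1,3-tricarboxylate
Conditions: 2 (1.5 equiv), NaH (0.2 equiv), THF, 0 °C; 1 added slowly, rt
Reagents that add atoms: none
Why: Malonate Michael addition to the β-carbon of the glutaconate gives the 3-substituted glutarate; slow addition of 1 to excess sodiomalonate keeps the acidic glutaconate from condensing with itself. No stereocentre forms because the two CH2CO2Me arms are identical.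

Step 2
Reactants: 3
Product: 5 5-methoxy-3-(2-methoxy-2-oxoethyl)-5-oxopentanoic acid, via diacid 4 (not isolated)
Conditions: CF3CO2H, CH2Cl2, rt; evaporate; then xylenes, 140 °C
Reagents that add atoms: none
Why: Acidolysis removes only the tert-butyl esters, and the resulting substituted malonic acid loses CO2 on heating (malonic acid decarboxylation), leaving one free acetic acid arm beside two methyl esters.

Step 3
Reactants: 5; 6 (4S)-4-benzyl-1,3-oxazolidin-2-one
Product: 8 dimethyl 3-{2-[(4S)-4-benzyl-2-oxo-1,3-oxazolidin-3-yl]-2-oxoethyl}pentanedioate, via mixed pivalic anhydride 7 (not isolated)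
Conditions: t-BuCOCl, Et3N, THF, −20 °C; then 6, LiCl, −20 °C → rt
Reagents that add atoms: none
Why: N-Acylation of the oxazolidinone through the mixed anhydride, which is attacked at its less hindered carbonyl; the LiCl/Et3N variant needs no strong base, so the methyl esters are not touched.

Step 4
Reactants: 8; 9 acetaldehyde
Product: 11 dimethyl 3-[(2S,3R)-1-[(4S)-4-benzyl-2-oxo-1,3-oxazolidin-3-yl]-3-hydroxy-1-oxobutan-2-yl]pentanedioate, via boron enolate 10 (not isolated)
Conditions: Bu2BOTf, i-Pr2NEt, CH2Cl2, 0 °C; 9, −78 → 0 °C; pH 7 buffer, MeOH, H2O2, 0 °C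
Reagents that add atoms: none
Why: Evans syn-aldol: soft enolisation affects only the imide and gives the (Z)-boron enolate, which reacts through a Zimmerman–Traxler chair on the face away from the benzyl group. This sets the future C3 in its final sense and the carbinol carbon (future C2) as R, syn to it.

Step 5
Reactants: 11
Product: 12 dimethyl 3-[(2S,3R)-1-[(4S)-4-benzyl-2-oxo-1,3-oxazolidin-3-yl]-1-oxo-3-[(triethylsilyl)oxy]butan-2-yl]pentanedioate
Conditions: Et3SiOTf, 2,6-lutidine, CH2Cl2, −78 °C
Reagents that add atoms: triethylsilyl trifluoromethanesulfonate, CC[Si](CC)(CC)OS(=O)(=O)C(F)(F)F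
Why: O-Silylation blocks retro-aldol cleavage and lactonisation onto the δ-esters during the next two steps; the triethylsilyl group is chosen because it comes off under the acetalisation conditions of step 8.

Step 6
Reactants: 12
Product: 13 dimethyl 3-[(2S,3R)-1-(ethylsulfanyl)-1-oxo-3-[(triethylsilyl)oxy]butan-2-yl]pentanedioate
Conditions: EtSH, n-BuLi, THF, 0 °C
Reagents that add atoms: ethanethiol, CCS
Why: Thiolate transacylation cleaves the exocyclic imide carbonyl and releases the auxiliary; methyl esters are inert to lithium ethanethiolate at 0 °C and the weakly basic thiolate should not epimerise the α-centre.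

Step 7
Reactants: 13
Product: 14 dimethyl 3-[(2S,3R)-1-oxo-3-[(triethylsilyl)oxy]butan-2-yl]pentanedioate
Conditions: Et3SiH, 10% Pd/C, acetone, rt
Reagents that add atoms: none
Why: Fukuyama reduction converts the thioester to the aldehyde under neutral conditions that leave methyl esters and the silyl ether alone and should not epimerise the α-centre.

Step 8
Reactants: 14
Product: 16 dimethyl 3-[(2S,3R)-3-hydroxy-1,1-dimethoxybutan-2-yl]pentanedioate, via TES-protected acetal 15 (not isolated)
Conditions: HC(OMe)3, MeOH, camphorsulfonic acid (cat.), 0 °C → rt; Et3N before concentration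
Reagents that add atoms: trimethyl orthoformate, COC(OC)OC; methanol, CO
Why: Acid-catalysed acetalisation with the orthoformate as water scavenger; the same acid in methanol then cleaves the triethylsilyl ether. Neutralising before evaporation and using 16 at once should keep the δ-hydroxy esters from lactonising.

Step 9
Reactants: 16
Product: 17 dimethyl 3-[(2S,3S)-3-(formyloxy)-1,1-dimethoxybutan-2-yl]pentanedioate
Conditions: HCO2H, PPh3, DIAD, THF, 0 °C → rt
Reagents that add atoms: formic acid, O=CO
Why: Mitsunobu reaction: formate displaces the alkoxyphosphonium group by SN2, which inverts the carbinol carbon to S, creates the anti C2/C3 relationship and installs the formate needed for step 10 in one operation.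

Step 10
Reactants: 17
Product: 19 methyl (2S,3S,4S)-3-(dimethoxymethyl)-4-(2-methoxy-2-oxoethyl)-2-methyl-3,4-dihydro-2H-pyran-5-carboxylate, via lactol 18 (not isolated)
Conditions: LiN(SiMe3)2 (1.2 equiv), THF, −78 → −20 °C; AcOH; then Et3N, MeSO2Cl, 0 °C → rt
Reagents that add atoms: none
Why: Proposed new method: LiN(SiMe3)2 reversibly enolises either acetate arm of 17, and the enolate carbon (C5) attacks the formate carbonyl on O1 through a six-membered chair, giving a lithium hemiacetal alkoxide in equilibrium with the ring-opened C-formyl ester enolate; after the AcOH quench, lactol 18 is mesylated at the C6 hydroxyl and loses it by E1cB elimination across C5–C6 to give the β-alkoxyacrylate. The closest known reactions are the Claisen formylation–cyclodehydration of δ-hydroxy esters and Baker–Venkataraman-type O-to-C acyl transfer, neither of which has been used to choose between two diastereotopic ester arms. The dihydropyran ring closes by C5–C6 bond formation, 6-exo-trig at the formate carbonyl. C4 becomes stereogenic in this step and is controlled by C2 and C3: with the C2 methyl equatorial the cis C3 acetal is axial, and the spectator arm avoids A(1,3) strain with the planar enolate by standing axial, anti to the acetal, which is the 3,4-trans (4S) arrangement. The selectivity needed is between the two arms; reversible enolisation by the weak amide base should let both enolates interconvert, so the difference is expressed in the C–C bond-forming transition state. Chemoselectivity rests on the formate being far more electrophilic than a methyl ester and on the only other intramolecular Claisen closure being four-membered; only one formyl group is tethered, so over-formylation cannot occur, and the acetal leaves C3 without an acidifying group, so the formate cannot be lost by elimination.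

Step 11
Reactants: 19
Product: 20 2-[(2S,3S,4S)-3-(dimethoxymethyl)-5-(methoxycarbonyl)-2-methyl-3,4-dihydro-2H-pyran-4-yl]acetic acid
Conditions: LiOH·H2O (1.1 equiv), THF–H2O, 0 °C; then 1 M HCl to pH 4–5, 0 °C
Reagents that add atoms: lithium hydroxide, [Li+].[OH-]
Why: Saponification of the aliphatic methyl ester only; the C5 ester is a vinylogous carbonate and much less electrophilic. With C3 masked as the acetal there is no E1cB ring-opening pathway under hydroxide.

Step 12
Reactants: 20; 21 4-(2-hydroxyethyl)benzene-1,2-diol (hydroxytyrosol)
Product: 22 methyl (2S,3S,4S)-4-{2-[2-(3,4-dihydroxyphenyl)ethoxy]-2-oxoethyl}-3-(dimethoxymethyl)-2-methyl-3,4-dihydro-2H-pyran-5-carboxylate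
Conditions: PPh3, DIAD, THF, 0 °C → rt
Reagents that add atoms: none
Why: Mitsunobu esterification: the primary alcohol of 21 is activated as its alkoxyphosphonium ion and displaced by the carboxylate of 20. The carboxylic acid is several pKa units more acidic than the catechol hydroxyls and should be the only pronucleophile engaged, so no phenol protection is needed; no stereocentre is involved.

Step 13
Reactants: 22
Product: 23 methyl (2S,3S,4S)-4-{2-[2-(3,4-dihydroxyphenyl)ethoxy]-2-oxoethyl}-3-formyl-2-methyl-3,4-dihydro-2H-pyran-5-carboxylate
Conditions: Amberlyst-15 (H+ form), acetone–H2O, rt; filtration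
Reagents that add atoms: water, O
Why: Acid-catalysed acetal hydrolysis on a sulfonic acid resin; work-up is by filtration, so the β-alkoxy aldehyde never meets base. The β-alkoxyacrylate, the aliphatic ester and the catechol tolerate mild aqueous acid.

## Compound list

1 | dimethyl (E)-pent-2-enedioate | COC(=O)C/C=C/C(=O)OC | starting material
2 | di-tert-butyl propanedioate | CC(C)(C)OC(=O)CC(=O)OC(C)(C)C | starting material
3 | 1,1-di-tert-butyl 3-methyl 2-(2-methoxy-2-oxoethyl)propane-1,1,3-tricarboxylate | COC(=O)CC(CC(=O)OC)C(C(=O)OC(C)(C)C)C(=O)OC(C)(C)C | intermediate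
4 | 2-(1,5-dimethoxy-1,5-dioxopentan-3-yl)propanedioic acid | COC(=O)CC(CC(=O)OC)C(C(=O)O)C(=O)O | intermediate (not isolated)
5 | 5-methoxy-3-(2-methoxy-2-oxoethyl)-5-oxopentanoic acid | COC(=O)CC(CC(=O)OC)CC(=O)O | intermediate
6 | (4S)-4-benzyl-1,3-oxazolidin-2-one | O=C1N[C@@H](Cc2ccccc2)CO1 | starting material
7 | 5-methoxy-3-(2-methoxy-2-oxoethyl)-5-oxopentanoic 2,2-dimethylpropanoic anhydride | COC(=O)CC(CC(=O)OC)CC(=O)OC(=O)C(C)(C)C | intermediate (not isolated)
8 | dimethyl 3-{2-[(4S)-4-benzyl-2-oxo-1,3-oxazolidin-3-yl]-2-oxoethyl}pentanedioate | COC(=O)CC(CC(=O)OC)CC(=O)N1[C@@H](Cc2ccccc2)COC1=O | intermediate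
9 | acetaldehyde | CC=O | starting material
10 | dimethyl 3-{(2Z)-2-[(4S)-4-benzyl-2-oxo-1,3-oxazolidin-3-yl]-2-[(dibutylboranyl)oxy]ethenyl}pentanedioate | CCCCB(CCCC)O/C(=C\C(CC(=O)OC)CC(=O)OC)N1[C@@H](Cc2ccccc2)COC1=O | intermediate (not isolated)
11 | dimethyl 3-[(2S,3R)-1-[(4S)-4-benzyl-2-oxo-1,3-oxazolidin-3-yl]-3-hydroxy-1-oxobutan-2-yl]pentanedioate | O=C(N1[C@@H](Cc2ccccc2)COC1=O)[C@@H](C(CC(=O)OC)CC(=O)OC)[C@H](O)C | intermediate
12 | dimethyl 3-[(2S,3R)-1-[(4S)-4-benzyl-2-oxo-1,3-oxazolidin-3-yl]-1-oxo-3-[(triethylsilyl)oxy]butan-2-yl]pentanedioate | O=C(N1[C@@H](Cc2ccccc2)COC1=O)[C@@H](C(CC(=O)OC)CC(=O)OC)[C@H](O[Si](CC)(CC)CC)C | intermediate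
13 | dimethyl 3-[(2S,3R)-1-(ethylsulfanyl)-1-oxo-3-[(triethylsilyl)oxy]butan-2-yl]pentanedioate | CCSC(=O)[C@@H](C(CC(=O)OC)CC(=O)OC)[C@H](O[Si](CC)(CC)CC)C | intermediate
14 | dimethyl 3-[(2S,3R)-1-oxo-3-[(triethylsilyl)oxy]butan-2-yl]pentanedioate | O=C[C@@H](C(CC(=O)OC)CC(=O)OC)[C@H](O[Si](CC)(CC)CC)C | intermediate
15 | dimethyl 3-[(2S,3R)-1,1-dimethoxy-3-[(triethylsilyl)oxy]butan-2-yl]pentanedioate | COC(OC)[C@@H](C(CC(=O)OC)CC(=O)OC)[C@H](O[Si](CC)(CC)CC)C | intermediate (not isolated)
16 | dimethyl 3-[(2S,3R)-3-hydroxy-1,1-dimethoxybutan-2-yl]pentanedioate | COC(OC)[C@@H](C(CC(=O)OC)CC(=O)OC)[C@H](O)C | intermediate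
17 | dimethyl 3-[(2S,3S)-3-(formyloxy)-1,1-dimethoxybutan-2-yl]pentanedioate | COC(OC)[C@@H](C(CC(=O)OC)CC(=O)OC)[C@@H](OC=O)C | intermediate
18 | methyl (2S,3S,4S)-3-(dimethoxymethyl)-6-hydroxy-4-(2-methoxy-2-oxoethyl)-2-methyltetrahydro-2H-pyran-5-carboxylate (C5/C6 epimers, target ring numbering) | COC(=O)C1C(O)O[C@@H](C)[C@@H](C(OC)OC)[C@@H]1CC(=O)OC | intermediate (not isolated)
19 | methyl (2S,3S,4S)-3-(dimethoxymethyl)-4-(2-methoxy-2-oxoethyl)-2-methyl-3,4-dihydro-2H-pyran-5-carboxylate | COC(=O)C1=CO[C@@H](C)[C@@H](C(OC)OC)[C@@H]1CC(=O)OC | intermediate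
20 | 2-[(2S,3S,4S)-3-(dimethoxymethyl)-5-(methoxycarbonyl)-2-methyl-3,4-dihydro-2H-pyran-4-yl]acetic acid | COC(=O)C1=CO[C@@H](C)[C@@H](C(OC)OC)[C@@H]1CC(=O)O | intermediate
21 | 4-(2-hydroxyethyl)benzene-1,2-diol (hydroxytyrosol) | OCCc1ccc(O)c(O)c1 | starting material
22 | methyl (2S,3S,4S)-4-{2-[2-(3,4-dihydroxyphenyl)ethoxy]-2-oxoethyl}-3-(dimethoxymethyl)-2-methyl-3,4-dihydro-2H-pyran-5-carboxylate | COC(=O)C1=CO[C@@H](C)[C@@H](C(OC)OC)[C@@H]1CC(=O)OCCc1ccc(O)c(O)c1 | intermediate
23 | methyl (2S,3S,4S)-4-{2-[2-(3,4-dihydroxyphenyl)ethoxy]-2-oxoethyl}-3-formyl-2-methyl-3,4-dihydro-2H-pyran-5-carboxylate | COC(=O)C1=CO[C@@H](C)[C@@H](C=O)[C@@H]1CC(=O)OCCc1ccc(O)c(O)c1 | target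

## Step count and least certain steps

Total: 13 steps. Longest linear sequence: 13 steps (1 → 23); the route is fully linear.

**Step 10 (key step, proposed new method).** The discrimination between the two diastereotopic arms may be poor if the chair preference is small or if the enolates do not interconvert before the C–C bond forms. The C2 alkoxide set free on collapse of the hemiacetal may lactonise onto the spectator arm, and the formyl group may be transferred to the amide base.
Fallback with known chemistry, from 17 back to 19: camphorsulfonic acid in methanol removes the formyl group, and evaporation of the methanol from toluene closes the δ-lactone methyl 2-[(2S,3S,4R)-3-(dimethoxymethyl)-2-methyl-6-oxooxan-4-yl]acetate F1. The arm choice there is under thermodynamic control, and the unwanted C4 epimer can be reopened in acidic methanol and recycled. Claisen formylation at the lactone α-carbon with LiN(i-Pr)2 and methyl formate gives methyl 2-[(2S,3S,4S)-3-(dimethoxymethyl)-5-(hydroxymethylidene)-2-methyl-6-oxooxan-4-yl]acetate F2. Acidic methanolysis opens the lactone to the methyl ester, the freed C2 hydroxyl recloses onto the formyl carbon, and mesylation/elimination as in step 10 returns to 19.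

**Step 9.** SN2 displacement at a secondary carbinol next to a doubly branched carbon may be slow. Elimination, or participation of an ester carbonyl (lactonisation with inversion), may then compete with formate delivery.
Fallback, from 16 back to 17: Dess–Martin oxidation gives the methyl ketone dimethyl 3-[(2R)-1,1-dimethoxy-3-oxobutan-2-yl]pentanedioate F3. Corey–Bakshi–Shibata reduction under reagent control ((R)-2-methyl-CBS-oxazaborolidine, BH3·SMe2) gives the anti alcohol dimethyl 3-[(2S,3S)-3-hydroxy-1,1-dimethoxybutan-2-yl]pentanedioate F4. Formylation with acetic formic anhydride and pyridine returns to 17.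

**Step 12.** The free catechol may be O-alkylated by the activated alcohol or oxidised by the azodicarboxylate, and the polar product may be hard to separate from the phosphine oxide.
Fallback, from 20 and 21 back to 22: silylation of 21 with t-BuMe2SiCl and imidazole gives tert-butyl{2-[3,4-bis(tert-butyldimethylsilyloxy)phenyl]ethoxy}dimethylsilane F5. Camphorsulfonic acid in methanol at 0 °C removes only the alkyl silyl ether to give 2-[3,4-bis(tert-butyldimethylsilyloxy)phenyl]ethan-1-ol F6. Steglich esterification with 20 (carbodiimide, DMAP) gives methyl (2S,3S,4S)-4-(2-{2-[3,4-bis(tert-butyldimethylsilyloxy)phenyl]ethoxy}-2-oxoethyl)-3-(dimethoxymethyl)-2-methyl-3,4-dihydro-2H-pyran-5-carboxylate F7. Et3N·3HF frees the catechol while C3 is still masked, returning to 22.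

**Step 13.** C3 may epimerise through the enol, or the ring may open and reclose on the new aldehyde, during prolonged acid treatment; the unmasked catechol aldehyde is also harder to purify.
Fallback, from 20 to 23: the acetal is hydrolysed at the acid stage under the same resin conditions to give 2-[(2S,3S,4S)-3-formyl-5-(methoxycarbonyl)-2-methyl-3,4-dihydro-2H-pyran-4-yl]acetic acid F8 (elenolic acid). The Mitsunobu coupling with 21 then becomes the last step and gives 23 directly under near-neutral conditions.

**Step 1.** The glutaconate is more acidic than the malonate, so self-condensation of 1 may outrun the cross addition.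
Fallback, from 1 back to 5: Mukaiyama–Michael addition of the tert-butyldimethylsilyl ketene acetal of tert-butyl acetate to 1 under Lewis acid catalysis (Me3SiOTf), where no base is present, gives 1-tert-butyl 5-methyl 3-(2-methoxy-2-oxoethyl)pentanedioate F9. CF3CO2H then gives 5 without a decarboxylation.

## Further compounds

F1 | step 10 | methyl 2-[(2S,3S,4R)-3-(dimethoxymethyl)-2-methyl-6-oxooxan-4-yl]acetate | O=C1O[C@@H](C)[C@@H](C(OC)OC)[C@H](CC(=O)OC)C1
F2 | step 10 | methyl 2-[(2S,3S,4S)-3-(dimethoxymethyl)-5-(hydroxymethylidene)-2-methyl-6-oxooxan-4-yl]acetate | O=C1O[C@@H](C)[C@@H](C(OC)OC)[C@H](CC(=O)OC)C1=CO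
F3 | step 9 | dimethyl 3-[(2R)-1,1-dimethoxy-3-oxobutan-2-yl]pentanedioate | COC(OC)[C@@H](C(CC(=O)OC)CC(=O)OC)C(C)=O
F4 | step 9 | dimethyl 3-[(2S,3S)-3-hydroxy-1,1-dimethoxybutan-2-yl]pentanedioate | COC(OC)[C@@H](C(CC(=O)OC)CC(=O)OC)[C@@H](O)C
F5 | step 12 | tert-butyl{2-[3,4-bis(tert-butyldimethylsilyloxy)phenyl]ethoxy}dimethylsilane | CC(C)(C)[Si](C)(C)OCCc1ccc(O[Si](C)(C)C(C)(C)C)c(O[Si](C)(C)C(C)(C)C)c1
F6 | step 12 | 2-[3,4-bis(tert-butyldimethylsilyloxy)phenyl]ethan-1-ol | OCCc1ccc(O[Si](C)(C)C(C)(C)C)c(O[Si](C)(C)C(C)(C)C)c1
F7 | step 12 | methyl (2S,3S,4S)-4-(2-{2-[3,4-bis(tert-butyldimethylsilyloxy)phenyl]ethoxy}-2-oxoethyl)-3-(dimethoxymethyl)-2-methyl-3,4-dihydro-2H-pyran-5-carboxylate | COC(=O)C1=CO[C@@H](C)[C@@H](C(OC)OC)[C@@H]1CC(=O)OCCc1ccc(O[Si](C)(C)C(C)(C)C)c(O[Si](C)(C)C(C)(C)C)c1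
F8 | step 13 | 2-[(2S,3S,4S)-3-formyl-5-(methoxycarbonyl)-2-methyl-3,4-dihydro-2H-pyran-4-yl]acetic acid | COC(=O)C1=CO[C@@H](C)[C@@H](C=O)[C@@H]1CC(=O)O
F9 | step 1 | 1-tert-butyl 5-methyl 3-(2-methoxy-2-oxoethyl)pentanedioate | COC(=O)CC(CC(=O)OC)CC(=O)OC(C)(C)C
A1 | alternative 1 | (1E,3E)-5-(benzyloxy)-1-methoxypenta-1,3-diene | CO/C=C/C=C/COCc1ccccc1
A2 | alternative 1 | (2S,3R,6S)-3-[(benzyloxy)methyl]-6-methoxy-2-methyl-3,6-dihydro-2H-pyran | CO[C@H]1O[C@@H](C)[C@@H](COCc2ccccc2)C=C1
A3 | alternative 1 | (5R,6S)-5-[(benzyloxy)methyl]-6-methyl-5,6-dihydro-2H-pyran-2-one | O=C1C=C[C@H](COCc2ccccc2)[C@H](C)O1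
A4 | alternative 2 | (E)-but-2-enal | C/C=C/C=O
A5 | alternative 2 | 1-methyl 5-{2-[3,4-bis(tert-butyldimethylsilyloxy)phenyl]ethyl} (3E)-2-(hydroxymethylidene)pent-3-enedioate (enol geometry not fixed) | COC(=O)C(=CO)/C=C/C(=O)OCCc1ccc(O[Si](C)(C)C(C)(C)C)c(O[Si](C)(C)C(C)(C)C)c1
A6 | alternative 2 | methyl (2S,3S,4S)-4-(2-{2-[3,4-bis(tert-butyldimethylsilyloxy)phenyl]ethoxy}-2-oxoethyl)-3-formyl-2-methyl-3,4-dihydro-2H-pyran-5-carboxylate | COC(=O)C1=CO[C@@H](C)[C@@H](C=O)[C@@H]1CC(=O)OCCc1ccc(O[Si](C)(C)C(C)(C)C)c(O[Si](C)(C)C(C)(C)C)c1
A7 | alternative 3 | 2-[3,4-bis(tert-butyldimethylsilyloxy)phenyl]ethyl (2E,4R,5S)-5-[(2-bromo-3-methoxy-3-oxoprop-1-en-1-yl)oxy]-4-{[(tert-butyldimethylsilyl)oxy]methyl}hex-2-enoate (bromoacrylate geometry not fixed) | COC(=O)C(Br)=CO[C@@H](C)[C@@H](CO[Si](C)(C)C(C)(C)C)/C=C/C(=O)OCCc1ccc(O[Si](C)(C)C(C)(C)C)c(O[Si](C)(C)C(C)(C)C)c1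
A8 | alternative 3 | methyl (2S,3R,4S)-4-(2-{2-[3,4-bis(tert-butyldimethylsilyloxy)phenyl]ethoxy}-2-oxoethyl)-3-{[(tert-butyldimethylsilyl)oxy]methyl}-2-methyl-3,4-dihydro-2H-pyran-5-carboxylate | COC(=O)C1=CO[C@@H](C)[C@@H](CO[Si](C)(C)C(C)(C)C)[C@@H]1CC(=O)OCCc1ccc(O[Si](C)(C)C(C)(C)C)c(O[Si](C)(C)C(C)(C)C)c1
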